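**Plan**

- Retrosynthesis: the two sulfate S–O bonds at O3 and O3' and the C3–O bond are cut first, then C4–C4a of ring C, then the O1–C2 aryl vinyl ether bond. The C2–C3–C4 chain goes back to the formyl carbon of 3,4-dihydroxybenzaldehyde (C2), CBr4 (C3) and methyl chloroformate (C4).
- Forward: rings A and B are bought. The ring B aldehyde is differentiated (4'-O-benzyl, 3'-O-allyl), homologated to the ynoate and joined to 3,5-dimethoxyphenol through O1–C2. Ring C is the only ring made and closes last at C4–C4a.
- Enabling feature: ring A is a phloroglucinol ether. Its carbon C4a lies ortho to the O1-bearing carbon and to the 5-oxygen and para to the 7-oxygen, so it can take the C4 acyl carbon under mild activation; the two candidate carbons are equivalent by symmetry.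
- Finish: C3 oxygen by lithiation–borylation–oxidation, chelation-directed 5-O-demethylation, deallylation, sulfation at O3 and O3', hydrogenolysis of the 4'-benzyl ether.
- Stereochemistry: the target has no stereocentre. The only stereo element is the Z alkene of the acrylic acid, set by anti addition of the phenoxide to the ynoate and lost when ring C becomes aromatic.

Key step: step 7

Remark: the target is written as the free bis(hydrogen sulfate), so 17 and 18 are drawn that way. They would be handled as potassium salts (cation exchange in the work-up of step 11, which also removes pyridine before the hydrogenolysis), and the acid form would be released at the end by a short cold pass over H+-form sulfonic acid resin.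

**Route**

Step 1
Reactants: 1 3,4-dihydroxybenzaldehyde
Product: 2 4-(benzyloxy)-3-hydroxybenzaldehyde
Conditions: BnBr (1.05 equiv), NaHCO3, DMF, 40 °C
Reagents that add atoms: benzyl bromide, BrCc1ccccc1
Why: Williamson etherification in which the weak base should ionise only the more acidic 4-hydroxyl (para to the formyl group), so that monobenzylation occurs there.

Step 2
Reactants: 2 4-(benzyloxy)-3-hydroxybenzaldehyde
Product: 3 3-(allyloxy)-4-(benzyloxy)benzaldehyde
Conditions: allyl bromide, K2CO3, DMF, rt
Reagents that add atoms: allyl bromide, C=CCBr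
Why: Williamson etherification of the remaining phenol with a reactive allylic halide.

Step 3
Reactants: 3 3-(allyloxy)-4-(benzyloxy)benzaldehyde
Product: 4 2-(allyloxy)-1-(benzyloxy)-4-(2,2-dibromoethenyl)benzene
Conditions: CBr4, PPh3, CH2Cl2, 0 °C
Reagents that add atoms: carbon tetrabromide, BrC(Br)(Br)Br
Why: Ramirez dibromo-olefination (first stage of the Corey–Fuchs homologation), a Wittig reaction of Ph3P=CBr2 that tolerates aryl allyl and benzyl ethers.

Step 4
Reactants: 4 2-(allyloxy)-1-(benzyloxy)-4-(2,2-dibromoethenyl)benzene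
Product: 6 methyl 3-[3-(allyloxy)-4-(benzyloxy)phenyl]prop-2-ynoate, via lithium arylacetylide 5 (not isolated)
Conditions: n-BuLi (2.1 equiv), THF, −78 °C; then ClCO2Me, −78 °C to rt
Reagents that add atoms: methyl chloroformate, COC(=O)Cl; n-butyllithium, [Li]CCCC (supplies only the lithium of 5)
Why: second stage of the Corey–Fuchs reaction (Br/Li exchange, Fritsch–Buttenberg–Wiechell rearrangement, deprotonation) followed by C-acylation of the acetylide, all at a temperature at which the ethers should not be metalated.

Step 5
Reactants: 6 methyl 3-[3-(allyloxy)-4-(benzyloxy)phenyl]prop-2-ynoate; 7 3,5-dimethoxyphenol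
Product: 8 methyl (Z)-3-[3-(allyloxy)-4-(benzyloxy)phenyl]-3-(3,5-dimethoxyphenoxy)acrylate
Conditions: K2CO3, DMF, 80 °C
Reagents that add atoms: none
Why: oxa-Michael addition of the phenoxide to the β-carbon of the ynoate with anti protonation of the allenolate, which should give mainly the Z vinylogous carbonate with ester and aryloxy group cis, as the ring closure needs.

Step 6
Reactants: 8 methyl (Z)-3-[3-(allyloxy)-4-(benzyloxy)phenyl]-3-(3,5-dimethoxyphenoxy)acrylate
Product: 9 (Z)-3-[3-(allyloxy)-4-(benzyloxy)phenyl]-3-(3,5-dimethoxyphenoxy)acrylic acid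
Conditions: LiOH·H2O, THF/MeOH/H2O, rt; then 1 M HCl, 0 °C, to pH 3
Reagents that add atoms: lithium hydroxide, [Li+].[OH-] (its oxygen ends in the carboxyl group)
Why: saponification of the methyl ester, expected to outrun addition–elimination at the β-carbon because that carbon is deactivated by its aryloxy and electron-rich aryl donors.

Step 7
Reactants: 9 (Z)-3-[3-(allyloxy)-4-(benzyloxy)phenyl]-3-(3,5-dimethoxyphenoxy)acrylic acid
Product: 11 2-[3-(allyloxy)-4-(benzyloxy)phenyl]-5,7-dimethoxy-4H-chromen-4-one, via mixed trifluoroacetic anhydride 10 (not isolated)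
Conditions: TFAA (2 equiv), CH2Cl2, 0 °C to rt
Reagents that add atoms: trifluoroacetic anhydride, O=C(OC(=O)C(F)(F)F)C(F)(F)F (its trifluoroacetyl group sits only in 10; no atom of it remains in 11)
Why: The acid is converted into mixed anhydride 10, which, helped by the liberated CF3CO2H, ionises toward a β-donor-stabilised acylium ion; this is attacked by the ring carbon ortho to the ether oxygen, and loss of a proton restores the arene and delivers the aromatic pyranone. The closest known reaction type is the intramolecular Friedel–Crafts acylation of β-aryloxycinnamic acids to flavones, run here in its mild anhydride-activated form. Ring C closes as a six-membered ring by electrophilic aromatic substitution, 6-exo-trig at the acyl carbon, forming C4–C4a. No stereocentre is created, and the Z alkene ends up inside the aromatic ring. The step needs chemoselectivity for ring A over the five-membered indenone closure onto ring B and over ionisation of the benzyl and allyl ethers; this is secured by the cis placement of acyl and aryloxy groups, the three oxygen donors ortho and para to the attacked carbon, and the absence of a strong Lewis or mineral acid. Regioselectivity is not an issue because the two ortho carbons of the 3,5-dimethoxyphenoxy ring are equivalent, and any E isomer carried along should equilibrate through the protonated push–pull alkene and funnel to the same product.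

Step 8
Reactants: 11 2-[3-(allyloxy)-4-(benzyloxy)phenyl]-5,7-dimethoxy-4H-chromen-4-one
Product: 14 2-[3-(allyloxy)-4-(benzyloxy)phenyl]-3-hydroxy-5,7-dimethoxy-4H-chromen-4-one, via 3-lithioflavone 12 (not isolated), via dimethyl flavon-3-ylboronate 13 (not isolated)
Conditions: LiN(i-Pr)2 (1.3 equiv), THF, −78 °C; B(OMe)3, −78 to 0 °C; then AcOH, 30% H2O2, 0 °C to rt
Reagents that add atoms: hydrogen peroxide, OO (the C3 oxygen); lithium diisopropylamide, CC(C)N([Li])C(C)C (lithium of 12 only); trimethyl borate, COB(OC)OC (boryl group of 13 only)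
Why: carbonyl-directed C3 lithiation of the flavone by the amide base, borylation and oxidative 1,2-migration of the boronate, a known sequence on 5,7-dimethoxyflavones in which the non-nucleophilic base should leave the ethers and the pyranone ring intact.

Step 9
Reactants: 14 2-[3-(allyloxy)-4-(benzyloxy)phenyl]-3-hydroxy-5,7-dimethoxy-4H-chromen-4-one
Product: 15 2-[3-(allyloxy)-4-(benzyloxy)phenyl]-3,5-dihydroxy-7-methoxy-4H-chromen-4-one
Conditions: MgI2·OEt2 (4 equiv), THF, 60 °C; then 1 M HCl
Reagents that add atoms: none
Why: chelation-directed ether cleavage in which magnesium bridges the C4 carbonyl and the 5-methoxy oxygen so that iodide removes only that methyl group by SN2, while the unchelated 7-methyl, benzyl and allyl ethers should stay; the excess reagent allows for the equivalent bound by the 3-hydroxyl.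

Step 10
Reactants: 15 2-[3-(allyloxy)-4-(benzyloxy)phenyl]-3,5-dihydroxy-7-methoxy-4H-chromen-4-one
Product: 16 2-[4-(benzyloxy)-3-hydroxyphenyl]-3,5-dihydroxy-7-methoxy-4H-chromen-4-one (4'-O-benzylrhamnetin)
Conditions: Pd(PPh3)4 (5 mol %), morpholine, degassed THF, rt
Reagents that add atoms: none
Why: Tsuji–Trost deallylation, in which zerovalent palladium ionises the aryl allyl ether to a π-allyl complex that morpholine intercepts, leaving the benzyl ether and the free phenols untouched.

Step 11
Reactants: 16 2-[4-(benzyloxy)-3-hydroxyphenyl]-3,5-dihydroxy-7-methoxy-4H-chromen-4-one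
Product: 17 2-(benzyloxy)-5-[5-hydroxy-7-methoxy-4-oxo-3-(sulfooxy)-4H-chromen-2-yl]phenyl hydrogen sulfate
Conditions: SO3·pyridine (5 equiv), pyridine/DMF, rt to 40 °C
Reagents that add atoms: sulfur trioxide–pyridine complex, O=S(=O)([O-])[n+]1ccccc1
Why: O-sulfation by SO3 transfer from the amine complex, expected at the 3- and 3'-hydroxyls only, because the 5-hydroxyl is locked in a six-membered hydrogen bond to C4=O and is the least reactive hydroxyl of flavonols toward such reagents, and O4' is blocked.

Step 12
Reactants: 17 4'-O-benzyl derivative of the target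
Product: 18 target
Conditions: H2 (1 atm), Pd/C (10% Pd), MeOH/H2O, rt; then sulfonic acid resin (H+ form), 0 °C
Reagents that add atoms: none
Why: hydrogenolysis of the benzyl aryl ether, which at atmospheric pressure should spare the aryl and enol sulfate monoesters and the C2=C3 bond of the flavonol.

**Compound list**

1 | 3,4-dihydroxybenzaldehyde | O=Cc1ccc(O)c(O)c1 | starting material
2 | 4-(benzyloxy)-3-hydroxybenzaldehyde | O=Cc1ccc(OCc2ccccc2)c(O)c1 | intermediate
3 | 3-(allyloxy)-4-(benzyloxy)benzaldehyde | O=Cc1ccc(OCc2ccccc2)c(OCC=C)c1 | intermediate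
4 | 2-(allyloxy)-1-(benzyloxy)-4-(2,2-dibromoethenyl)benzene | BrC(Br)=Cc1ccc(OCc2ccccc2)c(OCC=C)c1 | intermediate
5 | lithium [3-(allyloxy)-4-(benzyloxy)phenyl]acetylide (not isolated) | [Li]C#Cc1ccc(OCc2ccccc2)c(OCC=C)c1 | intermediate
6 | methyl 3-[3-(allyloxy)-4-(benzyloxy)phenyl]prop-2-ynoate | COC(=O)C#Cc1ccc(OCc2ccccc2)c(OCC=C)c1 | intermediate
7 | 3,5-dimethoxyphenol | COc1cc(O)cc(OC)c1 | starting material
8 | methyl (Z)-3-[3-(allyloxy)-4-(benzyloxy)phenyl]-3-(3,5-dimethoxyphenoxy)acrylate | COC(=O)/C=C(\Oc1cc(OC)cc(OC)c1)c1ccc(OCc2ccccc2)c(OCC=C)c1 | intermediate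
9 | (Z)-3-[3-(allyloxy)-4-(benzyloxy)phenyl]-3-(3,5-dimethoxyphenoxy)acrylic acid | OC(=O)/C=C(\Oc1cc(OC)cc(OC)c1)c1ccc(OCc2ccccc2)c(OCC=C)c1 | intermediate
10 | (Z)-3-[3-(allyloxy)-4-(benzyloxy)phenyl]-3-(3,5-dimethoxyphenoxy)acrylic trifluoroacetic anhydride (not isolated) | FC(F)(F)C(=O)OC(=O)/C=C(\Oc1cc(OC)cc(OC)c1)c1ccc(OCc2ccccc2)c(OCC=C)c1 | intermediate
11 | 2-[3-(allyloxy)-4-(benzyloxy)phenyl]-5,7-dimethoxy-4H-chromen-4-one | COc1cc(OC)c2c(=O)cc(-c3ccc(OCc4ccccc4)c(OCC=C)c3)oc2c1 | intermediate
12 | 3-lithio-2-[3-(allyloxy)-4-(benzyloxy)phenyl]-5,7-dimethoxy-4H-chromen-4-one (not isolated) | COc1cc(OC)c2c(=O)c([Li])c(-c3ccc(OCc4ccccc4)c(OCC=C)c3)oc2c1 | intermediate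
13 | dimethyl {2-[3-(allyloxy)-4-(benzyloxy)phenyl]-5,7-dimethoxy-4-oxo-4H-chromen-3-yl}boronate (not isolated) | COc1cc(OC)c2c(=O)c(B(OC)OC)c(-c3ccc(OCc4ccccc4)c(OCC=C)c3)oc2c1 | intermediate
14 | 2-[3-(allyloxy)-4-(benzyloxy)phenyl]-3-hydroxy-5,7-dimethoxy-4H-chromen-4-one | COc1cc(OC)c2c(=O)c(O)c(-c3ccc(OCc4ccccc4)c(OCC=C)c3)oc2c1 | intermediate
15 | 2-[3-(allyloxy)-4-(benzyloxy)phenyl]-3,5-dihydroxy-7-methoxy-4H-chromen-4-one | COc1cc(O)c2c(=O)c(O)c(-c3ccc(OCc4ccccc4)c(OCC=C)c3)oc2c1 | intermediate
16 | 2-[4-(benzyloxy)-3-hydroxyphenyl]-3,5-dihydroxy-7-methoxy-4H-chromen-4-one | COc1cc(O)c2c(=O)c(O)c(-c3ccc(OCc4ccccc4)c(O)c3)oc2c1 | intermediate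
17 | 2-(benzyloxy)-5-[5-hydroxy-7-methoxy-4-oxo-3-(sulfooxy)-4H-chromen-2-yl]phenyl hydrogen sulfate | COc1cc(O)c2c(=O)c(OS(=O)(=O)O)c(-c3ccc(OCc4ccccc4)c(OS(=O)(=O)O)c3)oc2c1 | intermediate
18 | target | COc1cc(O)c2c(=O)c(OS(=O)(=O)O)c(-c3ccc(O)c(OS(=O)(=O)O)c3)oc2c1 | target

**Step count**

Total: 12 steps. Longest linear sequence: 12 steps, from 1 to 18; phenol 7 enters at step 5.

**Steps most likely to fail**

Step 7. The mixed anhydride of this vinylogous carbonate may ionise too slowly, so that trifluoroacetylation of ring A or acid-induced loss of the benzyl group overtakes ring closure. The fallback sets out from acid 9 and uses a discrete acyl chloride with a Lewis acid at low temperature. Oxalyl chloride with catalytic DMF in CH2Cl2 at 0 °C should give (Z)-3-[3-(allyloxy)-4-(benzyloxy)phenyl]-3-(3,5-dimethoxyphenoxy)acryloyl chloride F1. After evaporation this is closed with SnCl4 (1.1 equiv) in CH2Cl2 at −78 °C in a classical Friedel–Crafts acylation on the same C4–C4a bond. The fallback comes back to the route at flavone 11.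

Step 9. The free 3-hydroxyl may bind magnesium first as a 3-olate/C4=O chelate, which withdraws Lewis acid from the 5-methoxy oxygen and liberates HI. The demethylation could then stall or be accompanied by acidolysis of the benzyl ether. The fallback sets out from flavonol 14 and masks the 3-hydroxyl with a group that the next deprotection removes anyway. Allyl bromide and K2CO3 in DMF should give 3-(allyloxy)-2-[3-(allyloxy)-4-(benzyloxy)phenyl]-5,7-dimethoxy-4H-chromen-4-one F2. MgI2·OEt2 in THF at 60 °C, now with no acidic proton present, cleaves the chelated 5-methyl ether to 3-(allyloxy)-2-[3-(allyloxy)-4-(benzyloxy)phenyl]-5-hydroxy-7-methoxy-4H-chromen-4-one F3. The Pd(PPh3)4/morpholine deallylation of step 10, with twice the morpholine, removes both allyl groups and comes back to the route at 16. If iodide also took off the 3-allyl group, the material would be 15 and would rejoin there.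

Step 11. Incomplete sulfation of the hydrogen-bonded 3-hydroxyl, or partial sulfation at O5, would give a mixture of highly polar salts that resists separation. The fallback sets out from triol 16 and installs the sulfates as neutral protected diesters. 2,2,2-Trichloroethyl chlorosulfate with Et3N and catalytic DMAP in THF at 0 °C should give the 3,3'-bis(2,2,2-trichloroethyl sulfate) F4, which can be purified on silica gel. Zn dust and HCO2NH4 in MeOH at rt then unmask both sulfate monoesters by reductive fragmentation. The fallback comes back to the route at 17.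

**Further compounds**

F1 | step 7 | (Z)-3-[3-(allyloxy)-4-(benzyloxy)phenyl]-3-(3,5-dimethoxyphenoxy)acryloyl chloride | O=C(Cl)/C=C(\Oc1cc(OC)cc(OC)c1)c1ccc(OCc2ccccc2)c(OCC=C)c1
F2 | step 9 | 3-(allyloxy)-2-[3-(allyloxy)-4-(benzyloxy)phenyl]-5,7-dimethoxy-4H-chromen-4-one | COc1cc(OC)c2c(=O)c(OCC=C)c(-c3ccc(OCc4ccccc4)c(OCC=C)c3)oc2c1
F3 | step 9 | 3-(allyloxy)-2-[3-(allyloxy)-4-(benzyloxy)phenyl]-5-hydroxy-7-methoxy-4H-chromen-4-one | COc1cc(O)c2c(=O)c(OCC=C)c(-c3ccc(OCc4ccccc4)c(OCC=C)c3)oc2c1
F4 | step 11 | 2-(benzyloxy)-5-{5-hydroxy-7-methoxy-4-oxo-3-[(2,2,2-trichloroethoxy)sulfonyloxy]-4H-chromen-2-yl}phenyl 2,2,2-trichloroethyl sulfate | COc1cc(O)c2c(=O)c(OS(=O)(=O)OCC(Cl)(Cl)Cl)c(-c3ccc(OCc4ccccc4)c(OS(=O)(=O)OCC(Cl)(Cl)Cl)c3)oc2c1
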